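The route rests on cutting the bond between C1 of the 4-methoxyphenyl ring and the ketone carbon of the C(=O)–CH2 bridge, and on making it at the alkyne oxidation level. The bridge ketone carbon is disguised as the terminal sp carbon of an arylacetylene that already carries the 4-methylpentanoyl chain between two O-methylated phenols. A Sonogashira coupling with 4-iodoanisole joins both halves in one operation under near-neutral conditions. The step exploits the electronic mismatch of the two rings: the para-methoxy donor ring and the acyl-bearing resorcinol acceptor ring polarise the resulting diarylalkyne, so acid hydration places oxygen only on the carbon next to the anisole ring. Chelation-controlled ether cleavage finishes the synthesis.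

Key step: step 3

Remark: the target contains no stereocentre and no stereogenic double bond, so it is one achiral compound and no step has to control configuration.

Step 1
Reactants: 1 4-methylpentanoyl chloride; 2 N,O-dimethylhydroxylamine hydrochloride
Product: 3 N-methoxy-N,4-dimethylpentanamide
Conditions: K2CO3 (2.2 equiv), EtOAc/H2O, 0 °C → rt
Reagents that add atoms: none
Why: Schotten–Baumann N-acylation of the liberated hydroxylamine by the acid chloride should give the Weinreb amide, with carbonate taking up both equivalents of HCl.

Step 2
Reactants: 4 1-ethynyl-3,5-dimethoxybenzene; 3 N-methoxy-N,4-dimethylpentanamide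
Product: 7 1-(4-ethynyl-2,6-dimethoxyphenyl)-4-methylpentan-1-one, via dilithiated alkyne 5 (not isolated), via lithium hemiaminal adduct 6 (not isolated)
Conditions: n-BuLi (2.1 equiv), TMEDA (1.1 equiv), THF, −78 → 0 °C; then 3 (1.0 equiv), −78 → −30 °C; 1 M HCl quench
Reagents that add atoms: none
Why: The first equivalent of n-BuLi forms the lithium acetylide and the second performs a directed ortho-metalation at C4, the only position flanked by both methoxy groups, after which the far more reactive aryllithium site of 5 takes up the single equivalent of Weinreb amide 3 at low temperature while the acetylide stays idle, and the chelated adduct 6 blocks over-addition until the acidic quench (Weinreb ketone synthesis).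

Step 3
Reactants: 7 1-(4-ethynyl-2,6-dimethoxyphenyl)-4-methylpentan-1-one; 8 4-iodoanisole
Product: 9 1-{2,6-dimethoxy-4-[(4-methoxyphenyl)ethynyl]phenyl}-4-methylpentan-1-one
Conditions: PdCl2(PPh3)2 (2 mol %), CuI (4 mol %), Et3N, THF, rt, argon, slow addition of 7
Reagents that add atoms: none
Why: Pd(0) inserts into the C–I bond of 8, CuI and Et3N convert the terminal alkyne of 7 (acidified by the para-acyl group) into a copper acetylide, and transmetalation followed by reductive elimination forms the bond between C1 of the 4-methoxyphenyl ring and the sp carbon that later becomes the bridge ketone carbon. The reaction type is the Sonogashira coupling of an aryl iodide with an arylacetylene. Both carbons react with inverted polarity relative to a Friedel–Crafts acylation (latent acyl carbon as nucleophile, anisole para carbon as electrophile), so no acylium ion or strong Lewis acid meets the nucleophilic dimethoxyarene ring and the para position is fixed by the iodine atom. No ring is closed and no stereocentre is formed. The step needs chemoselectivity for the alkyne C–H over the enolisable, sterically shielded ketone, which the weak amine base secures, and cross-coupling over homocoupling, which exclusion of oxygen and slow addition of 7 secure. The donor ring on one alkyne carbon and the acceptor ring on the other are thereby set up for the regioselective hydration of step 4.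

Step 4
Reactants: 9 1-{2,6-dimethoxy-4-[(4-methoxyphenyl)ethynyl]phenyl}-4-methylpentan-1-one
Product: 10 1-{2,6-dimethoxy-4-[2-(4-methoxyphenyl)-2-oxoethyl]phenyl}-4-methylpentan-1-one
Conditions: p-TsOH·H2O (1 equiv), aqueous EtOH, reflux
Reagents that add atoms: water, O
Why: In this Brønsted acid-catalysed Markovnikov hydration of a push–pull diarylalkyne, protonation at the alkyne carbon bound to the acyl-bearing ring gives the vinyl cation conjugated with the para-methoxy group, water adds at that carbon, and tautomerisation should give only the 4-methoxyphenyl ketone.

Step 5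
Reactants: 10 1-{2,6-dimethoxy-4-[2-(4-methoxyphenyl)-2-oxoethyl]phenyl}-4-methylpentan-1-one
Product: 11 1-{2,6-dihydroxy-4-[2-(4-methoxyphenyl)-2-oxoethyl]phenyl}-4-methylpentan-1-one (target)
Conditions: AlCl3 (6 equiv), CH2Cl2, 0 °C → rt; 1 M HCl work-up
Reagents that add atoms: none
Why: Each methoxy group ortho to the 4-methylpentanoyl carbonyl can sit in a six-membered aluminium chelate and lose its methyl group to chloride (chelation-controlled Lewis acid cleavage of ortho-acyl aryl methyl ethers), whereas the methoxy group of the anisoyl ring cannot chelate and should survive as it does in AlCl3-mediated Friedel–Crafts acylations of anisole.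

Compound list
1 | 4-methylpentanoyl chloride | CC(C)CCC(=O)Cl | starting material
2 | N,O-dimethylhydroxylamine hydrochloride | CNOC.Cl | starting material
3 | N-methoxy-N,4-dimethylpentanamide | CC(C)CCC(=O)N(C)OC | intermediate
4 | 1-ethynyl-3,5-dimethoxybenzene | C#Cc1cc(OC)cc(OC)c1 | starting material
5 | dilithiated alkyne: lithium (4-lithio-3,5-dimethoxyphenyl)acetylide | [Li]C#Cc1cc(OC)c([Li])c(OC)c1 | intermediate
6 | lithium hemiaminal adduct of 5 and 3 (transient, racemic) | [Li]C#Cc1cc(OC)c(C(O[Li])(CCC(C)C)N(C)OC)c(OC)c1 | intermediate
7 | 1-(4-ethynyl-2,6-dimethoxyphenyl)-4-methylpentan-1-one | C#Cc1cc(OC)c(C(=O)CCC(C)C)c(OC)c1 | intermediate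
8 | 4-iodoanisole | COc1ccc(I)cc1 | starting material
9 | 1-{2,6-dimethoxy-4-[(4-methoxyphenyl)ethynyl]phenyl}-4-methylpentan-1-one | COc1ccc(C#Cc2cc(OC)c(C(=O)CCC(C)C)c(OC)c2)cc1 | intermediate
10 | 1-{2,6-dimethoxy-4-[2-(4-methoxyphenyl)-2-oxoethyl]phenyl}-4-methylpentan-1-one | COc1ccc(C(=O)Cc2cc(OC)c(C(=O)CCC(C)C)c(OC)c2)cc1 | intermediate
11 | 1-{2,6-dihydroxy-4-[2-(4-methoxyphenyl)-2-oxoethyl]phenyl}-4-methylpentan-1-one | COc1ccc(C(=O)Cc2cc(O)c(C(=O)CCC(C)C)c(O)c2)cc1 | target

Total step count: 5
Longest linear sequence: 5 steps (1 → 3 → 7 → 9 → 10 → 11), or four steps counted from 4.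

Steps most likely to fail

Step 2. Ring lithiation of the acetylide may stay incomplete, or acylation at the acetylide terminus may compete with acylation at the aryl site. The fallback sets out from 4 and comes back at 7, and it removes the alkyne C–H from play so that only one carbanion is present. Compound 4 is deprotonated with n-BuLi (1 equiv, THF, −78 °C) and silylated with TIPSCl to give [(3,5-dimethoxyphenyl)ethynyl]triisopropylsilane F1. A single directed ortho-metalation (n-BuLi, THF, 0 °C) and acylation with 3 should give 1-{2,6-dimethoxy-4-[(triisopropylsilyl)ethynyl]phenyl}-4-methylpentan-1-one F2. TBAF in THF then releases 7.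

Step 5. The cleavage may stall after the first ether. On forcing, the methyl ether of the anisoyl ring may be lost, because its oxygen lies para to a Lewis acid-bound carbonyl. The fallback sets out from 9 and comes back at 11, and it moves the ether cleavage in front of the hydration. At that stage the anisole ring carries an alkyne instead of a carbonyl group and its ether is an ordinary, slower-reacting aryl methyl ether. BBr3 (2.2 equiv, CH2Cl2, −78 → −20 °C), which diarylalkynes tolerate, should convert 9 into 1-{2,6-dihydroxy-4-[(4-methoxyphenyl)ethynyl]phenyl}-4-methylpentan-1-one F3. The acid hydration of step 4 applied to F3 then gives 11 directly.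

Step 4. Protonation of an alkyne deactivated by the acceptor ring may be slow. Forcing acid could then start protodeacylation of the hindered ketone, or the regioselectivity of water addition could erode. The fallback sets out from 7 and comes back at 10. It avoids alkyne hydration altogether and fixes the position of the oxygen by construction, while still forming the same aryl–carbon bond. Hydroboration of 7 with dicyclohexylborane (THF, 0 °C) and buffered oxidation with NaBO3 should give 2-[3,5-dimethoxy-4-(4-methylpentanoyl)phenyl]acetaldehyde F4. Commercial 4-methoxyphenylmagnesium bromide (THF, −78 °C, LaCl3·2LiCl to suppress enolisation) should add to the aldehyde in preference to the shielded ketone and give racemic 1-{4-[2-hydroxy-2-(4-methoxyphenyl)ethyl]-2,6-dimethoxyphenyl}-4-methylpentan-1-one F5. Dess–Martin oxidation then gives 10.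

Further compounds
F1 | step 2 | [(3,5-dimethoxyphenyl)ethynyl]triisopropylsilane | COc1cc(C#C[Si](C(C)C)(C(C)C)C(C)C)cc(OC)c1
F2 | step 2 | 1-{2,6-dimethoxy-4-[(triisopropylsilyl)ethynyl]phenyl}-4-methylpentan-1-one | COc1cc(C#C[Si](C(C)C)(C(C)C)C(C)C)cc(OC)c1C(=O)CCC(C)C
F3 | step 5 | 1-{2,6-dihydroxy-4-[(4-methoxyphenyl)ethynyl]phenyl}-4-methylpentan-1-one | COc1ccc(C#Cc2cc(O)c(C(=O)CCC(C)C)c(O)c2)cc1
F4 | step 4 | 2-[3,5-dimethoxy-4-(4-methylpentanoyl)phenyl]acetaldehyde | O=CCc1cc(OC)c(C(=O)CCC(C)C)c(OC)c1
F5 | step 4 | 1-{4-[2-hydroxy-2-(4-methoxyphenyl)ethyl]-2,6-dimethoxyphenyl}-4-methylpentan-1-one (racemic) | COc1ccc(C(O)Cc2cc(OC)c(C(=O)CCC(C)C)c(OC)c2)cc1
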